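**Retrosynthetic overview**

1. The strategy rests on the five-membered lactol-lactone fused to ring B: the acetal carbon (the only stereocentre) sits on one ring B carbon, the lactone carbonyl carbon on the neighbouring ring B carbon, and the ring oxygen joins them. This ring is cut back to an aryl bromide with an aldehyde beside it, carbon monoxide and 4-methoxybenzyl alcohol.
2. The seven-membered dioxepinone (depsidone) ring is opened first at the diaryl ether C–O bond (intramolecular copper-mediated O-arylation at the bromide ortho to a ring B aldehyde), then at the aryl ester (carbodiimide coupling of a ring A acid with a ring B phenol).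
3. Ring B comes from 2,6-dihydroxybenzaldehyde by dibromination, chelation-controlled differentiation of the two phenols, acetal masking of the first aldehyde and lithiation between the two bromines to bring in the second aldehyde. Ring A comes from methyl orsellinate by formylation between its hydroxyls.
4. Order of ring formation: seven-membered ring (ester, then ether), then the five-membered lactol-lactone, then oxidative removal of three 4-methoxybenzyl groups.

Key step: step 13

Assumption: the free lactol of the target can lose its configuration by ring opening to the formyl acid, so it is carried as a 4-methoxybenzyl acetal and freed only in the last step under neutral, cold conditions. The ligand DTBM-SEGPHOS, 5,5'-bis[bis(3,5-di-tert-butyl-4-methoxyphenyl)phosphino]-4,4'-bi-1,3-benzodioxole, is taken as whichever enantiomer delivers the S acetal.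

**Route**

Step 1
Reactants: 1 methyl orsellinate (methyl 2,4-dihydroxy-6-methylbenzoate)
Product: 2 methyl 3-formyl-2,4-dihydroxy-6-methylbenzoate
Conditions: Cl2CHOMe, TiCl4, CH2Cl2, −10 °C to rt; then ice/H2O
Reagents that add atoms: dichloromethyl methyl ether, COC(Cl)Cl; water, O
Why: Rieche formylation, in which titanium binds the phenols and should deliver the electrophile mainly to the carbon between the two hydroxyls (ortho to both), any 5-formyl isomer being removed by crystallisation.

Step 2
Reactants: 2 methyl 3-formyl-2,4-dihydroxy-6-methylbenzoate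
Product: 3 methyl 3-formyl-2-hydroxy-4-[(4-methoxybenzyl)oxy]-6-methylbenzoate
Conditions: 4-methoxybenzyl chloride (1.05 equiv), K2CO3 (1.1 equiv), DMF, rt
Reagents that add atoms: 4-methoxybenzyl chloride, COc1ccc(CCl)cc1
Why: Williamson etherification at the 4-hydroxyl, the more acidic and less hindered phenol, while the 2-hydroxyl is held between ester and aldehyde by hydrogen bonding.

Step 3
Reactants: 3 methyl 3-formyl-2-hydroxy-4-[(4-methoxybenzyl)oxy]-6-methylbenzoate
Product: 4 3-formyl-2-hydroxy-4-[(4-methoxybenzyl)oxy]-6-methylbenzoic acid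
Conditions: KOH, DMSO–H2O, 80 °C; then 1 M HCl, 0 °C
Reagents that add atoms: potassium hydroxide, [K+].[OH-]
Why: saponification of a hindered salicylate in aqueous DMSO, the phenoxide formed first shielding the aldehyde from hydroxide and cold acidification avoiding decarboxylation.

Step 4
Reactants: 5 2,6-dihydroxybenzaldehyde
Product: 6 3,5-dibromo-2,6-dihydroxybenzaldehyde
Conditions: Br2 (2.05 equiv), AcOH, rt
Reagents that add atoms: bromine, BrBr
Why: electrophilic aromatic bromination at the two positions that are each ortho to one hydroxyl and para to the other, position 4 being meta to both hydroxyls and para to the aldehyde.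

Step 5
Reactants: 6 3,5-dibromo-2,6-dihydroxybenzaldehyde
Product: 7 3,5-dibromo-2-hydroxy-6-[(4-methoxybenzyl)oxy]benzaldehyde
Conditions: 4-methoxybenzyl chloride (1.0 equiv), K2CO3 (1.0 equiv), DMF, rt
Reagents that add atoms: 4-methoxybenzyl chloride, COc1ccc(CCl)cc1
Why: Williamson etherification that should stop after one alkylation, because the aldehyde oxygen chelates only one hydroxyl and the remaining, chelated phenol reacts far more slowly.

Step 6
Reactants: 7 3,5-dibromo-2-hydroxy-6-[(4-methoxybenzyl)oxy]benzaldehyde
Product: 8 3,5-dibromo-2-[(tert-butyldimethylsilyl)oxy]-6-[(4-methoxybenzyl)oxy]benzaldehyde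
Conditions: t-BuMe2SiCl, imidazole, DMF, rt
Reagents that add atoms: tert-butyldimethylsilyl chloride, CC(C)(C)[Si](C)(C)Cl
Why: silylation of the phenol that will later carry the ester, giving a base-stable cover for the lithiation in step 8.

Step 7
Reactants: 8 3,5-dibromo-2-[(tert-butyldimethylsilyl)oxy]-6-[(4-methoxybenzyl)oxy]benzaldehyde
Product: 9 2-{3,5-dibromo-2-[(tert-butyldimethylsilyl)oxy]-6-[(4-methoxybenzyl)oxy]phenyl}-1,3-dioxolane
Conditions: Me3SiOCH2CH2OSiMe3, Me3SiOSO2CF3 (5 mol%), CH2Cl2, −78 to −20 °C; pyridine quench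
Reagents that add atoms: 1,2-bis(trimethylsilyloxy)ethane, C[Si](C)(C)OCCO[Si](C)(C)C
Why: silyl-triflate-catalysed acetalisation, which works on hindered aldehydes at low temperature and spares the aryl silyl and 4-methoxybenzyl ethers, the dioxolane shielding this carbon from the lithium amide and later keeping the ester-bearing ring carbon unactivated.

Step 8
Reactants: 9 2-{3,5-dibromo-2-[(tert-butyldimethylsilyl)oxy]-6-[(4-methoxybenzyl)oxy]phenyl}-1,3-dioxolane
Product: 11 2,6-dibromo-3-[(tert-butyldimethylsilyl)oxy]-4-(1,3-dioxolan-2-yl)-5-[(4-methoxybenzyl)oxy]benzaldehyde, via aryllithium 10 (not isolated)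
Conditions: LiN(iPr)2, THF, −78 °C; DMF, −78 to −40 °C; aq. NH4Cl
Reagents that add atoms: N,N-dimethylformamide, CN(C)C=O
Why: deprotonation of the only ring C–H, acidified by two flanking bromines, with a lithium amide (no bromine–lithium exchange) followed by formylation with DMF, the 2,6-dibromoaryllithium holding at −78 °C without loss of LiBr.

Step 9
Reactants: 11 2,6-dibromo-3-[(tert-butyldimethylsilyl)oxy]-4-(1,3-dioxolan-2-yl)-5-[(4-methoxybenzyl)oxy]benzaldehyde
Product: 12 2,6-dibromo-4-(1,3-dioxolan-2-yl)-3-hydroxy-5-[(4-methoxybenzyl)oxy]benzaldehyde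
Conditions: Bu4NF, AcOH, THF, 0 °C
Reagents that add atoms: none
Why: fluoride cleavage of the aryl silyl ether, buffered with acetic acid so that the phenoxide is protonated at once and the acetal, aldehyde and bromides are left alone.

Step 10
Reactants: 4 3-formyl-2-hydroxy-4-[(4-methoxybenzyl)oxy]-6-methylbenzoic acid; 12 2,6-dibromo-4-(1,3-dioxolan-2-yl)-3-hydroxy-5-[(4-methoxybenzyl)oxy]benzaldehyde
Product: 13 depside, 2,4-dibromo-6-(1,3-dioxolan-2-yl)-3-formyl-5-[(4-methoxybenzyl)oxy]phenyl 3-formyl-2-hydroxy-4-[(4-methoxybenzyl)oxy]-6-methylbenzoate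
Conditions: DCC, 4-(dimethylamino)pyridine (cat.), CH2Cl2, 0 °C to rt
Reagents that add atoms: none
Why: Steglich esterification, in which the carbodiimide-activated acid acylates the phenol of 12 while its own 2-hydroxyl, hydrogen-bonded between aldehyde and carboxyl, does not compete (the usual behaviour in depside synthesis).

Step 11
Reactants: 13 depside
Product: 14 7-bromo-9-(1,3-dioxolan-2-yl)-3,8-bis[(4-methoxybenzyl)oxy]-1-methyl-11-oxo-11H-dibenzo[b,e][1,4]dioxepine-4,6-dicarbaldehyde
Conditions: CuI (30 mol%), N,N-dimethylglycine (60 mol%), Cs2CO3 (2 equiv), 1,4-dioxane (0.005 M), 90 °C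
Reagents that add atoms: none
Why: intramolecular Ullmann diaryl ether synthesis, in which the ring A phenoxide can reach only the bromide ortho to the ester oxygen (seven-membered ring), that bromide is activated by its ortho aldehyde, and the acetal on the other ring B aldehyde carbon keeps the ester-bearing carbon closed to Smiles-type ipso attack.

Step 12
Reactants: 14 depsidone acetal
Product: 15 bromo trialdehyde depsidone, 7-bromo-3,8-bis[(4-methoxybenzyl)oxy]-1-methyl-11-oxo-11H-dibenzo[b,e][1,4]dioxepine-4,6,9-tricarbaldehyde
Conditions: 1 M HCl, THF, rt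
Reagents that add atoms: water, O
Why: acid hydrolysis of an aryl dioxolane flanked by two oxygen donors, fast under conditions too mild to touch the aryl 4-methoxybenzyl ethers or the hindered aryl ester.

Step 13
Reactants: 15 bromo trialdehyde depsidone; 16 4-methoxybenzyl alcohol; 17 carbon monoxide
Product: 19 tris(4-methoxybenzyl) lactol-lactone, the skeleton of 15 in which C7 carries the lactone carbonyl and C6 the acetal carbon of a fused five-membered ring C6–CH(OCH2C6H4OMe)–O–C(=O)–C7, S at the acetal carbon, via hemiacetal 18 (not isolated)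
Conditions: Pd(OAc)2 (5 mol%), DTBM-SEGPHOS (6 mol%, of the sense that gives the S acetal), CO (1 atm), 16 (3 equiv), Na2CO3 (2 equiv), 4 Å sieves, toluene, 80 °C
Reagents that add atoms: 4-methoxybenzyl alcohol (16), COc1ccc(CO)cc1; carbon monoxide (17), [C-]#[O+]
Why: Proposed new method: zerovalent palladium, formed from Pd(OAc)2 and the bisphosphine under CO, should add oxidatively to the single C–Br bond and take up CO to give an aroyl complex of divalent palladium, while the aldehyde on the neighbouring ring B carbon equilibrates with alcohol 16 to both enantiomers of hemiacetal 18; the hemiacetal hydroxyl then binds palladium and C–O reductive elimination from the six-membered acyl(alkoxo)palladacycle closes the lactone and returns zerovalent palladium. The closest known reaction type is the palladium-catalysed carbonylation of 2-bromobenzaldehydes in alcohols to racemic 3-alkoxyphthalides; new here is a chiral ligand that selects between rapidly exchanging hemiacetal enantiomers (a dynamic kinetic resolution). The five-membered lactol-lactone ring closes by attack of the hemiacetal oxygen on the acyl carbon in a 5-exo-trig mode, which forms the aryl–C(=O) bond and the C(=O)–O bond in one catalytic turn. The S configuration at the acetal carbon is set by the ligand, because the two diastereomeric palladacycles eliminate at different rates and the slower hemiacetal enantiomer reverts through the aldehyde. The step needs site selection among three aldehydes, secured because only the aldehyde ortho to the bromide can reach the acyl metal through a five-membered closure, and selection against open ester formation by free alcohol, secured by intramolecular delivery, by the insoluble weak base and by holding 16 at 3 equiv. The product has no free hydroxyl at the acetal carbon, so it cannot open and racemise under these conditions.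

Step 14
Reactants: 19 tris(4-methoxybenzyl) lactol-lactone
Product: 20 target CNP0296574.1, the S lactol with free hydroxyls at C3, C8 and the lactol carbon
Conditions: DDQ (4 equiv), CH2Cl2–pH 7 phosphate buffer (10:1), 0 °C to rt
Reagents that add atoms: none
Why: oxidative cleavage of 4-methoxybenzyl ethers with DDQ, each group being oxidised at its own benzylic carbon and leaving as 4-methoxybenzaldehyde, so that no bond to the acetal carbon is broken and the S configuration should be kept under buffered, cold conditions.

**Compound list**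

1 | methyl orsellinate (methyl 2,4-dihydroxy-6-methylbenzoate) | COC(=O)c1c(C)cc(O)cc1O | starting material
2 | methyl 3-formyl-2,4-dihydroxy-6-methylbenzoate | COC(=O)c1c(C)cc(O)c(C=O)c1O | intermediate
3 | methyl 3-formyl-2-hydroxy-4-[(4-methoxybenzyl)oxy]-6-methylbenzoate | COC(=O)c1c(C)cc(OCc2ccc(OC)cc2)c(C=O)c1O | intermediate
4 | 3-formyl-2-hydroxy-4-[(4-methoxybenzyl)oxy]-6-methylbenzoic acid | OC(=O)c1c(C)cc(OCc2ccc(OC)cc2)c(C=O)c1O | intermediate
5 | 2,6-dihydroxybenzaldehyde | Oc1cccc(O)c1C=O | starting material
6 | 3,5-dibromo-2,6-dihydroxybenzaldehyde | Oc1c(Br)cc(Br)c(O)c1C=O | intermediate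
7 | 3,5-dibromo-2-hydroxy-6-[(4-methoxybenzyl)oxy]benzaldehyde | Oc1c(Br)cc(Br)c(OCc2ccc(OC)cc2)c1C=O | intermediate
8 | 3,5-dibromo-2-[(tert-butyldimethylsilyl)oxy]-6-[(4-methoxybenzyl)oxy]benzaldehyde | CC(C)(C)[Si](C)(C)Oc1c(Br)cc(Br)c(OCc2ccc(OC)cc2)c1C=O | intermediate
9 | 2-{3,5-dibromo-2-[(tert-butyldimethylsilyl)oxy]-6-[(4-methoxybenzyl)oxy]phenyl}-1,3-dioxolane | CC(C)(C)[Si](C)(C)Oc1c(Br)cc(Br)c(OCc2ccc(OC)cc2)c1C1OCCO1 | intermediate
10 | aryllithium of 9, lithium on the carbon between the two bromines | CC(C)(C)[Si](C)(C)Oc1c(Br)c([Li])c(Br)c(OCc2ccc(OC)cc2)c1C1OCCO1 | intermediate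
11 | 2,6-dibromo-3-[(tert-butyldimethylsilyl)oxy]-4-(1,3-dioxolan-2-yl)-5-[(4-methoxybenzyl)oxy]benzaldehyde | CC(C)(C)[Si](C)(C)Oc1c(Br)c(C=O)c(Br)c(OCc2ccc(OC)cc2)c1C1OCCO1 | intermediate
12 | 2,6-dibromo-4-(1,3-dioxolan-2-yl)-3-hydroxy-5-[(4-methoxybenzyl)oxy]benzaldehyde | Oc1c(Br)c(C=O)c(Br)c(OCc2ccc(OC)cc2)c1C1OCCO1 | intermediate
13 | depside, 2,4-dibromo-6-(1,3-dioxolan-2-yl)-3-formyl-5-[(4-methoxybenzyl)oxy]phenyl 3-formyl-2-hydroxy-4-[(4-methoxybenzyl)oxy]-6-methylbenzoate | Cc1cc(OCc2ccc(OC)cc2)c(C=O)c(O)c1C(=O)Oc1c(Br)c(C=O)c(Br)c(OCc2ccc(OC)cc2)c1C1OCCO1 | intermediate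
14 | 7-bromo-9-(1,3-dioxolan-2-yl)-3,8-bis[(4-methoxybenzyl)oxy]-1-methyl-11-oxo-11H-dibenzo[b,e][1,4]dioxepine-4,6-dicarbaldehyde | Cc1cc(OCc3ccc(OC)cc3)c(C=O)c2c1C(=O)Oc1c(C3OCCO3)c(OCc3ccc(OC)cc3)c(Br)c(C=O)c1O2 | intermediate
15 | bromo trialdehyde depsidone, 7-bromo-3,8-bis[(4-methoxybenzyl)oxy]-1-methyl-11-oxo-11H-dibenzo[b,e][1,4]dioxepine-4,6,9-tricarbaldehyde | Cc1cc(OCc3ccc(OC)cc3)c(C=O)c2c1C(=O)Oc1c(C=O)c(OCc3ccc(OC)cc3)c(Br)c(C=O)c1O2 | intermediate
16 | 4-methoxybenzyl alcohol | COc1ccc(CO)cc1 | starting material
17 | carbon monoxide | [C-]#[O+] | starting material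
18 | hemiacetal of 15 with 16 at the aldehyde next to the bromide, both configurations in equilibrium | Cc1cc(OCc3ccc(OC)cc3)c(C=O)c2c1C(=O)Oc1c(C=O)c(OCc3ccc(OC)cc3)c(Br)c(C(O)OCc3ccc(OC)cc3)c1O2 | intermediate
19 | tris(4-methoxybenzyl) lactol-lactone, S at the acetal carbon | Cc1cc(OCc3ccc(OC)cc3)c(C=O)c2c1C(=O)Oc1c(C=O)c(OCc3ccc(OC)cc3)c3c(c1O2)[C@@H](OCc1ccc(OC)cc1)OC3=O | intermediate
20 | CNP0296574.1, S lactol | Cc1cc(O)c(C=O)c2c1C(=O)Oc1c(C=O)c(O)c3c(c1O2)[C@@H](O)OC3=O | target

**Step count**

Total: 14 steps. Longest linear sequence: 11 steps (from 5, steps 4 to 14); the ring A branch (steps 1 to 3) joins at step 10.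

**Steps most likely to fail**

Step 13. The acyl transfer to the hemiacetal may escape the control of the ligand and give low enantiomeric excess. The aroyl palladium may also be captured by free alcohol to give the open ester, or the C–Br bond may be reduced through β-hydride loss from a palladium alkoxide. The fallback uses known chemistry and sets out from 15. The same closure is run without asymmetric induction: Pd(OAc)2 with 4,5-bis(diphenylphosphino)-9,9-dimethylxanthene, Na2CO3, CO and 16 in toluene. This is the established carbonylation of 2-bromobenzaldehydes in alcohols and should give the racemic tris(4-methoxybenzyl) lactol-lactone F1. Because the alkyl acetal is configurationally stable, preparative chromatography on a chiral stationary phase should separate the S enantiomer, which is 19, from the R enantiomer F2. The route is rejoined at 19.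

Step 11. The C–O coupling at a bromide with two ortho substituents may be slow, because the ring A phenoxide is weakly nucleophilic and can tie up copper as a salicylaldehyde chelate. Base-induced cleavage of the aryl ester or intermolecular coupling could then take over. The fallback reverses the order to ether first and lactone last, the classical depsidone sequence, and sets out from 12 and 4. Alkylation of the free phenol of 12 with 4-methoxybenzyl chloride and K2CO3 gives the symmetrical 2,6-dibromo-4-(1,3-dioxolan-2-yl)-3,5-bis[(4-methoxybenzyl)oxy]benzaldehyde F3, whose two bromides are equivalent. Acid 4 with 4-methoxybenzyl chloride and KHCO3 in DMF gives 4-methoxybenzyl 3-formyl-2-hydroxy-4-[(4-methoxybenzyl)oxy]-6-methylbenzoate F4. Intermolecular Ullmann coupling of the phenol of F4 with F3 (CuI, picolinic acid, K3PO4, DMSO, 90 °C) gives the diaryl ether F5. Trifluoroacetic acid with pentamethylbenzene in CH2Cl2, then water, removes the ester, the three ethers and the dioxolane to give the trihydroxy trialdehyde acid F6. DCC at high dilution closes the only possible seven-membered lactone, onto the hydroxyl ortho to the ether oxygen, to give the dihydroxy bromo trialdehyde depsidone F7. 4-Methoxybenzyl chloride (2 equiv) with K2CO3 then re-protects the two phenols, and the route is rejoined at 15.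

Step 14. Oxidation at the benzylic carbon of the acetal 4-methoxybenzyl group may be slow, since its oxygen is a poor donor. During long contact with water and the acidic hydroquinone, the freed lactol may open to the formyl acid and reclose, which would erode the configuration. The fallback separates the lactol release from the phenol deprotection by using a photolabile acetal, and sets out from 15. The carbonylative closure of step 13 is run with 2-nitrobenzyl alcohol in place of 16 to give the S 2-nitrobenzyl acetal F8. DDQ then removes only the two aryl 4-methoxybenzyl ethers, the electron-poor nitrobenzyl acetal being inert, to give the diphenol 2-nitrobenzyl acetal F9. Irradiation at 365 nm in dry acetonitrile at 0 °C releases the lactol under neutral, water-free conditions, with 2-nitrosobenzaldehyde as the only co-product. The route is rejoined at 20.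

**Further compounds**

F1 | step 13 | racemic tris(4-methoxybenzyl) lactol-lactone | Cc1cc(OCc3ccc(OC)cc3)c(C=O)c2c1C(=O)Oc1c(C=O)c(OCc3ccc(OC)cc3)c3c(c1O2)C(OCc1ccc(OC)cc1)OC3=O
F2 | step 13 | R enantiomer of 19 | Cc1cc(OCc3ccc(OC)cc3)c(C=O)c2c1C(=O)Oc1c(C=O)c(OCc3ccc(OC)cc3)c3c(c1O2)[C@H](OCc1ccc(OC)cc1)OC3=O
F3 | step 11 | 2,6-dibromo-4-(1,3-dioxolan-2-yl)-3,5-bis[(4-methoxybenzyl)oxy]benzaldehyde | O=Cc1c(Br)c(OCc2ccc(OC)cc2)c(C2OCCO2)c(OCc2ccc(OC)cc2)c1Br
F4 | step 11 | 4-methoxybenzyl 3-formyl-2-hydroxy-4-[(4-methoxybenzyl)oxy]-6-methylbenzoate | Cc1cc(OCc2ccc(OC)cc2)c(C=O)c(O)c1C(=O)OCc1ccc(OC)cc1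
F5 | step 11 | diaryl ether of F4 and F3 | Cc1cc(OCc2ccc(OC)cc2)c(C=O)c(Oc2c(OCc3ccc(OC)cc3)c(C3OCCO3)c(OCc3ccc(OC)cc3)c(Br)c2C=O)c1C(=O)OCc1ccc(OC)cc1
F6 | step 11 | trihydroxy trialdehyde diaryl ether acid | Cc1cc(O)c(C=O)c(Oc2c(O)c(C=O)c(O)c(Br)c2C=O)c1C(=O)O
F7 | step 11 | dihydroxy bromo trialdehyde depsidone | Cc1cc(O)c(C=O)c2c1C(=O)Oc1c(C=O)c(O)c(Br)c(C=O)c1O2
F8 | step 14 | S 2-nitrobenzyl acetal with two aryl 4-methoxybenzyl ethers | Cc1cc(OCc3ccc(OC)cc3)c(C=O)c2c1C(=O)Oc1c(C=O)c(OCc3ccc(OC)cc3)c3c(c1O2)[C@@H](OCc1ccccc1[N+](=O)[O-])OC3=O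
F9 | step 14 | S 2-nitrobenzyl acetal diphenol | Cc1cc(O)c(C=O)c2c1C(=O)Oc1c(C=O)c(O)c3c(c1O2)[C@@H](OCc1ccccc1[N+](=O)[O-])OC3=O
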